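**Retrosynthetic overview**
- All skeletal carbons come from triacetic acid lactone 1 (masked triketide, future A ring) and the enantiopure glycidate 2 (C2, C3, C4 and the B ring, with both stereocentres); they are joined through dianion 3 to acylpyrone 4.
- Key step: 4 → open-chain triketo ester 5 → Claisen closure of the carbocyclic A ring (6) → 6-endo epoxide opening that closes the pyranone C ring, giving 4'-O-methylaromadendrin 7 in one operation.
- Late stage: O-demethylation to aromadendrin 8, then two Friedel–Crafts C–C bonds at C6 and C8 from 4-hydroxybenzyl alcohol 9 (via quinone methide 10 and mono-adducts 11 and 12) give the target 13.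
- Ring order: the B ring and the two hydroxybenzyl rings are bought; A and then C are built together in step 2.

Assumption: methyl (2R,3S)-3-(4-methoxyphenyl)glycidate 2 (the industrial diltiazem intermediate) is bought enantiopure.

**Route**

Step 1
Reactants: 1 4-hydroxy-6-methyl-2H-pyran-2-one (triacetic acid lactone, 2.2 equiv); 2 methyl (2R,3S)-3-(4-methoxyphenyl)oxirane-2-carboxylate (1.0 equiv)
Product: 4 4-hydroxy-6-{2-[(2R,3S)-3-(4-methoxyphenyl)oxiran-2-yl]-2-oxoethyl}-2H-pyran-2-one, via dilithio triacetic acid lactone dianion 3 (not isolated)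
Conditions: LDA (4.4 equiv), THF–DMPU, −78 °C, 1 h; then 2, −78 → −40 °C; AcOH quench at −78 °C, pH 4 buffer work-up
Reagents that add atoms: none
Why: Claisen-type C-acylation of the O,C-dianion of triacetic acid lactone at its 6-methyl carbon by an ester (known dianion chemistry of this pyrone); the second equivalent of dianion takes up the acidic β-keto proton of the product so no free amide base meets the glycidate, and neither epoxide stereocentre is touched because the epoxide C–H does not enolise.

Step 2
Reactants: 4 4-hydroxy-6-{2-[(2R,3S)-3-(4-methoxyphenyl)oxiran-2-yl]-2-oxoethyl}-2H-pyran-2-one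
Product: 7 (2R,3R)-3,5,7-trihydroxy-2-(4-methoxyphenyl)chroman-4-one (4'-O-methylaromadendrin), via open-chain triketo ester 5 (not isolated), via acylphloroglucinol epoxide 6 (not isolated)
Conditions: Mg(OMe)2 (8 equiv), MeOH, Ar, 25 → 60 °C; then HCl/MeOH to pH 1, 0 → 45 °C (one pot)
Reagents that add atoms: none
Why: Proposed new method: Mg(OMe)2 opens the 2-pyrone at the lactone carbonyl to the magnesium-chelated methyl 3,5,7-triketo ester 5, whose C6 carbanion undergoes intramolecular Claisen condensation onto the ester and aromatises to acylphloroglucinol 6 (closest known reaction type: the biomimetic Mg(OMe)2 conversion of 6-(2-oxoalkyl)-4-hydroxy-2-pyrones into acylphloroglucinols), and the ortho-phenol so created opens the epoxide 6-endo at the p-methoxybenzylic carbon on acidification (closest known reaction type: acid cyclisation of 2'-hydroxychalcone epoxides to trans-dihydroflavonols); C3 is the untouched glycidate C2, and C2 arises by inversion at the benzylic carbon (or by 2,3-trans closure of the benzylic cation), giving (2R,3R).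

Step 3
Reactants: 7 (2R,3R)-3,5,7-trihydroxy-2-(4-methoxyphenyl)chroman-4-one
Product: 8 (2R,3R)-3,5,7-trihydroxy-2-(4-hydroxyphenyl)chroman-4-one ((+)-aromadendrin)
Conditions: BBr3 (6 equiv), CH2Cl2, −78 → 0 °C; then ice-water
Reagents that add atoms: none
Why: Lewis-acid cleavage of an aryl methyl ether (BBr3 demethylation); the 3-OH and 5-OH are held as boron chelates of the C4 carbonyl, C3 is not enolised, and any reversible C2–O1 ionisation recloses to the more stable 2,3-trans isomer.

Step 4
Reactants: 8 (2R,3R)-3,5,7-trihydroxy-2-(4-hydroxyphenyl)chroman-4-one; 9 4-hydroxybenzyl alcohol (2.3 equiv, slow addition)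
Product: 13 gericudranin D, via p-quinone methide 10 (not isolated), via 6-mono(4-hydroxybenzyl)aromadendrin 11 (not isolated), via 8-mono(4-hydroxybenzyl)aromadendrin 12 (not isolated)
Conditions: TsOH·H2O (10 mol%), 1,4-dioxane, 60 °C, Ar
Reagents that add atoms: none
Why: Acid-catalysed Friedel–Crafts hydroxybenzylation through p-quinone methide 10; C6 and C8 of the phloroglucinol A ring are the only strongly nucleophilic carbons, so both mono-adducts converge on the 6,8-bis adduct, and no stereocentre is formed or lost under the mild acid.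

**Compound list**

1 | 4-hydroxy-6-methyl-2H-pyran-2-one (triacetic acid lactone) | Cc1cc(O)cc(=O)o1 | starting material
2 | methyl (2R,3S)-3-(4-methoxyphenyl)oxirane-2-carboxylate | COC(=O)[C@@H]1O[C@H]1c1ccc(OC)cc1 | starting material
3 | dilithio O4,C7-dianion of triacetic acid lactone | [Li+].[Li+].[CH2-]c1cc([O-])cc(=O)o1 | intermediate
4 | 4-hydroxy-6-{2-[(2R,3S)-3-(4-methoxyphenyl)oxiran-2-yl]-2-oxoethyl}-2H-pyran-2-one | O=C(Cc1cc(O)cc(=O)o1)[C@@H]1O[C@H]1c1ccc(OC)cc1 | intermediate
5 | methyl 7-[(2R,3S)-3-(4-methoxyphenyl)oxiran-2-yl]-3,5,7-trioxoheptanoate (formed as its magnesium enolate) | COC(=O)CC(=O)CC(=O)CC(=O)[C@@H]1O[C@H]1c1ccc(OC)cc1 | intermediate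
6 | [(2R,3S)-3-(4-methoxyphenyl)oxiran-2-yl](2,4,6-trihydroxyphenyl)methanone | O=C(c1c(O)cc(O)cc1O)[C@@H]1O[C@H]1c1ccc(OC)cc1 | intermediate
7 | (2R,3R)-3,5,7-trihydroxy-2-(4-methoxyphenyl)chroman-4-one (4'-O-methylaromadendrin) | O=C1c2c(O)cc(O)cc2O[C@H](c2ccc(OC)cc2)[C@H]1O | intermediate
8 | (2R,3R)-3,5,7-trihydroxy-2-(4-hydroxyphenyl)chroman-4-one ((+)-aromadendrin) | O=C1c2c(O)cc(O)cc2O[C@H](c2ccc(O)cc2)[C@H]1O | intermediate
9 | 4-hydroxybenzyl alcohol | OCc1ccc(O)cc1 | starting material
10 | 4-methylidenecyclohexa-2,5-dien-1-one (p-quinone methide) | C=C1C=CC(=O)C=C1 | intermediate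
11 | (2R,3R)-3,5,7-trihydroxy-6-(4-hydroxybenzyl)-2-(4-hydroxyphenyl)chroman-4-one | O=C1c2c(O)c(Cc3ccc(O)cc3)c(O)cc2O[C@H](c2ccc(O)cc2)[C@H]1O | intermediate
12 | (2R,3R)-3,5,7-trihydroxy-8-(4-hydroxybenzyl)-2-(4-hydroxyphenyl)chroman-4-one | O=C1c2c(O)cc(O)c(Cc3ccc(O)cc3)c2O[C@H](c2ccc(O)cc2)[C@H]1O | intermediate
13 | gericudranin D, (2R,3R)-3,5,7-trihydroxy-6,8-bis(4-hydroxybenzyl)-2-(4-hydroxyphenyl)chroman-4-one | O=C1c2c(O)c(Cc3ccc(O)cc3)c(O)c(Cc3ccc(O)cc3)c2O[C@H](c2ccc(O)cc2)[C@H]1O | target

**Totals**

Total step count: 4. Longest linear sequence: 4 steps (1 or 2 → 4 → 7 → 8 → 13).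

**Three steps most likely to fail, with fallbacks**

Step 2 (most risky). The triketo ester can cyclise in the aldol mode to a resorcylate instead of the Claisen mode. The phenoxide or a diketone enolate can also open the epoxide 5-exo at the α-carbon, giving coumaranone or furanone by-products. The dihydroflavonol itself is base-labile. The fallback separates the two ring closures and replaces the epoxide by a base-stable thioether. It sets out from 4: BnSH and SnCl4 in CH2Cl2 at −20 °C open the epoxide at the benzylic carbon to 6-[(3S)-4-(benzylsulfanyl)-3-hydroxy-4-(4-methoxyphenyl)-2-oxobutyl]-4-hydroxy-2H-pyran-2-one F1 (benzylic epimers, which do not matter). Mg(OMe)2 in MeOH then performs only the pyrone-to-acylphloroglucinol Claisen rearrangement, giving (2S)-3-(benzylsulfanyl)-2-hydroxy-3-(4-methoxyphenyl)-1-(2,4,6-trihydroxyphenyl)propan-1-one F2. AgBF4 in CH2Cl2 at 0 °C activates the sulfide, and the ortho-phenol traps the p-methoxybenzylic cation to close the C ring 2,3-trans with C3 unchanged. The fallback comes back to the route at 7.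

Step 1. The strongly basic dianion may deprotonate or ring-open the glycidic ester instead of acylating, and the third acidic proton of the product stalls conversion. The fallback replaces the ester acylation by an aldol addition followed by oxidation. It sets out from 2: DIBAL-H in CH2Cl2 at −78 °C gives (2R,3S)-3-(4-methoxyphenyl)oxirane-2-carbaldehyde F3. This far more electrophilic partner is added to dianion 3 at −78 °C, giving 4-hydroxy-6-{2-hydroxy-2-[(2S,3S)-3-(4-methoxyphenyl)oxiran-2-yl]ethyl}-2H-pyran-2-one F4 (carbinol epimers; epoxide geometry as in 2). Dess–Martin periodinane with NaHCO3 in CH2Cl2 oxidises the carbinol. The fallback comes back to the route at 4.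

Step 4. 4-Hydroxybenzyl alcohol can self-condense on its own phenol ring or alkylate the B ring and the newly attached benzyl rings, giving oligomers. The fallback uses a masked donor that cannot self-condense easily and moves the demethylation to the end as a global deprotection. It sets out from 7 (before step 3): 4-methoxybenzyl alcohol (2.2 equiv) with TsOH·H2O in dioxane at 60 °C gives (2R,3R)-3,5,7-trihydroxy-6,8-bis(4-methoxybenzyl)-2-(4-methoxyphenyl)chroman-4-one F5. BBr3 in CH2Cl2 (−78 → 0 °C) then cleaves all three methyl ethers. The fallback comes back to the route at 13.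

**Further compounds**

F1 | step 2 | 6-[(3S)-4-(benzylsulfanyl)-3-hydroxy-4-(4-methoxyphenyl)-2-oxobutyl]-4-hydroxy-2H-pyran-2-one (benzylic epimers) | O=C(Cc1cc(O)cc(=O)o1)[C@H](O)C(SCc1ccccc1)c1ccc(OC)cc1
F2 | step 2 | (2S)-3-(benzylsulfanyl)-2-hydroxy-3-(4-methoxyphenyl)-1-(2,4,6-trihydroxyphenyl)propan-1-one (benzylic epimers) | O=C(c1c(O)cc(O)cc1O)[C@H](O)C(SCc1ccccc1)c1ccc(OC)cc1
F3 | step 1 | (2R,3S)-3-(4-methoxyphenyl)oxirane-2-carbaldehyde | O=C[C@@H]1O[C@H]1c1ccc(OC)cc1
F4 | step 1 | 4-hydroxy-6-{2-hydroxy-2-[(2S,3S)-3-(4-methoxyphenyl)oxiran-2-yl]ethyl}-2H-pyran-2-one (carbinol epimers) | OC(Cc1cc(O)cc(=O)o1)[C@@H]1O[C@H]1c1ccc(OC)cc1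
F5 | step 4 | (2R,3R)-3,5,7-trihydroxy-6,8-bis(4-methoxybenzyl)-2-(4-methoxyphenyl)chroman-4-one | O=C1c2c(O)c(Cc3ccc(OC)cc3)c(O)c(Cc3ccc(OC)cc3)c2O[C@H](c2ccc(OC)cc2)[C@H]1O
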